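**Retrosynthetic overview**

1. Locants used throughout: C-1 CH–OAc, C-2/C-3 oxirane carbons (C-3 carries CH3), C-4 CH2, C-5 CH–O-isovaleryl, C-6 ring-fusion CH, C-7 ring-fusion C–CH3, C-8/C-9 cyclopentane CH2 groups, C-10 C(OH)(i-Pr); α is the face of the C-1 oxygen, β the face of the C-7 methyl.
2. Endgame: both esters and the hydroxyls at C-5 and C-10 come last; C-5–OH and C-6–H arise from hydroboration of a C-5=C-6 alkene, C-10–OH from oxidation of a C-10 boronic ester.
3. Key disconnection: the cyclopentane is cut at C-8–C-9 and C-6–C-10 to a cycloheptenylboronic ester (boron on C-6, CH2I on the quaternary C-7) and (3-methylbut-1-en-2-yl)lithium. In one operation the bis(alkenyl)borate closes a six-membered boracycle by radical attack of C-8 on C-9, and this ring contracts to the cyclopentane when C-6 shifts from boron to C-10.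
4. Enabling feature: in the five-membered ring the oxygen-bearing quaternary C-10 is bonded directly to the ring-fusion carbon C-6, which is flanked by the oxygenated C-5 of the seven-membered ring and by the quaternary C-7 carrying the CH2 group C-8. A C-10–B bond and a C-5=C-6 double bond therefore stand in for the 1,3-diol, and C-6 can travel from boron as an intact alkenyl group.
5. Ring order: seven-membered ring (ring-closing metathesis of an acyclic β-keto ester made by asymmetric allylic alkylation), then the oxirane (hydroxyl-directed epoxidation), then the cyclopentane (key step).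

Key step: step 11

Remark: 2-bromo-3-methylbut-1-ene (16) is taken as a purchasable reagent; it is otherwise available in one step by Markovnikov addition of HBr to 3-methylbut-1-yne.

**Route**

Step 1
Reactants: 1 methyl 2-methyl-3-oxobutanoate; 2 3-bromo-2-methylprop-1-ene
Product: 4 methyl 2,6-dimethyl-3-oxohept-6-enoate (racemic at the epimerisable C-2), via sodium lithium dianion 3 (not isolated)
Conditions: NaH, THF, 0 °C; n-BuLi, 0 °C; then 2, 0 °C → rt
Reagents that add atoms: none
Why: Weiler dianion γ-alkylation, in which the more basic terminal carbon of the acetoacetate dianion is alkylated by the allylic bromide; no stereocentre of consequence is set.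

Step 2
Reactants: 5 (E)-but-2-enal
Product: 6 (E)-but-2-ene-1,1-diyl diacetate
Conditions: Ac2O, FeCl3 (1 mol %), 0 °C → rt
Reagents that add atoms: acetic anhydride CC(=O)OC(C)=O
Why: Lewis-acid-catalysed acylal formation from an enal and acetic anhydride; no stereocentre is formed.

Step 3
Reactants: 4 methyl 2,6-dimethyl-3-oxohept-6-enoate; 6 (E)-but-2-ene-1,1-diyl diacetate
Product: 7 methyl (2R)-2-[(1R,2E)-1-acetoxybut-2-en-1-yl]-2,6-dimethyl-3-oxohept-6-enoate
Conditions: [Pd(C3H5)Cl]2 (2.5 mol %), (R,R)-DACH-phenyl Trost ligand (7.5 mol %), NaH, THF, 0 °C → rt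
Reagents that add atoms: none
Why: Trost asymmetric allylic alkylation, in which zerovalent palladium ionises one enantiotopic acetate of the gem-diacetate and the β-keto ester enolate attacks the acetoxy-bearing allyl terminus inside the chiral pocket, which should set C-1 and, through the facial bias on the enolate, the quaternary C-7; should the sense of induction prove opposite, the (S,S)-ligand is used.

Step 4
Reactants: 7 methyl (2R)-2-[(1R,2E)-1-acetoxybut-2-en-1-yl]-2,6-dimethyl-3-oxohept-6-enoate
Product: 8 methyl (1R,7R)-7-acetoxy-1,5-dimethyl-2-oxocyclohept-5-ene-1-carboxylate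
Conditions: second-generation Grubbs catalyst (5 mol %), CH2Cl2, 40 °C
Reagents that add atoms: none
Why: Ring-closing metathesis between the propenyl group and the 1,1-disubstituted alkene closes the seven-membered ring with loss of propene, helped by the quaternary centre; no stereocentre is touched.

Step 5
Reactants: 8 methyl (1R,7R)-7-acetoxy-1,5-dimethyl-2-oxocyclohept-5-ene-1-carboxylate
Product: 10 methyl (1R,7R)-7-acetoxy-1,5-dimethyl-2-(trifluoromethanesulfonyloxy)cyclohepta-2,5-diene-1-carboxylate, via potassium enolate 9 (not isolated)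
Conditions: KN(SiMe3)2, THF, −78 °C; PhNTf2, −78 → 0 °C
Reagents that add atoms: N-phenylbis(trifluoromethanesulfonimide) O=S(=O)(N(c1ccccc1)S(=O)(=O)C(F)(F)F)C(F)(F)F
Why: Enol triflate formation, where enolisation can occur only towards C-5 because C-7 is quaternary and the potassium enolate is O-sulfonylated; no stereocentre changes.

Step 6
Reactants: 10 methyl (1R,7R)-7-acetoxy-1,5-dimethyl-2-(trifluoromethanesulfonyloxy)cyclohepta-2,5-diene-1-carboxylate
Product: 11 (6R,7R)-6-hydroxy-7-(hydroxymethyl)-4,7-dimethylcyclohepta-1,4-dien-1-yl trifluoromethanesulfonate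
Conditions: i-Bu2AlH, CH2Cl2, −78 → 0 °C; aqueous Rochelle salt
Reagents that add atoms: none
Why: Aluminium hydride reduction converts the methyl ester into the neopentyl primary alcohol (C-8) and cleaves the acetate, while the vinyl triflate is inert at low temperature; no stereocentre changes.

Step 7
Reactants: 11 (6R,7R)-6-hydroxy-7-(hydroxymethyl)-4,7-dimethylcyclohepta-1,4-dien-1-yl trifluoromethanesulfonate
Product: 12 enol triflate epoxy diol (α-oxirane at C-2/C-3 syn to the C-1 α-hydroxyl; C-7 β-methyl α-CH2OH; C-5=C-6 with triflate on C-6)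
Conditions: VO(acac)2 (5 mol %), t-BuOOH, CH2Cl2, 0 °C → rt
Reagents that add atoms: tert-butyl hydroperoxide CC(C)(C)OO
Why: Hydroxyl-directed epoxidation by a pentavalent vanadium alkylperoxide (Sharpless–Michaelson type) delivers oxygen to the allylic C-2=C-3 bond from the face of the C-1 hydroxyl, the electron-poor enol triflate double bond staying untouched.

Step 8
Reactants: 12 enol triflate epoxy diol
Product: 13 alkenylboronic ester diol (pinacolboryl on C-6 in place of the triflate of 12)
Conditions: PdCl2(PPh3)2 (3 mol %), PPh3, B2pin2, KOPh, toluene, 50 °C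
Reagents that add atoms: bis(pinacolato)diboron CC1(C)OB(OC1(C)C)B1OC(C)(C)C(C)(C)O1
Why: Miyaura borylation, in which the vinyl triflate adds oxidatively to zerovalent palladium and transmetalation with phenoxide-activated B2pin2 followed by reductive elimination gives the alkenylboronic ester with the double bond in place.

Step 9
Reactants: 13 alkenylboronic ester diol
Product: 14 neopentyl iodide (C-8 CH2I in place of CH2OH of 13; C-1 α-OH free)
Conditions: PPh3, I2, imidazole, toluene/MeCN, rt → 60 °C
Reagents that add atoms: iodine II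
Why: Appel-type iodination (Garegg–Samuelsson conditions) through the alkoxyphosphonium salt takes the primary alcohol, the secondary C-1 hydroxyl between a quaternary carbon and the oxirane reacting much more slowly.

Step 10
Reactants: 14 neopentyl iodide
Product: 15 triethylsilyl ether of 14 (C-1 α-OSiEt3)
Conditions: Et3SiOTf, 2,6-lutidine, CH2Cl2, −78 °C
Reagents that add atoms: triethylsilyl trifluoromethanesulfonate CC[Si](CC)(CC)OS(=O)(=O)C(F)(F)F
Why: Silylation of the remaining secondary alcohol with a silyl triflate and a hindered pyridine base protects C-1–OH against the organolithium of the next step.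

Step 11
Reactants: 15 triethylsilyl ether of 14; 16 2-bromo-3-methylbut-1-ene
Product: 19 tertiary allylic boronic ester with the cyclopentane closed (C-5=C-6 double bond; C-10 β-pinacolboryl α-isopropyl; C-7 β-methyl; C-1 α-OSiEt3; α-oxirane at C-2/C-3), via (3-methylbut-1-en-2-yl)lithium 17 (not isolated), via lithium bis(alkenyl)borate 18 (not isolated)
Conditions: 16, t-BuLi (2 equiv), Et2O, −78 °C; then 15, THF, −78 °C; then NiBr2(DME) (10 mol %), 4,4′-di-tert-butyl-2,2′-bipyridine (12 mol %), −78 °C → rt
Reagents that add atoms: none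
Why: Proposed new method: addition of alkenyllithium 17 to the boronic ester gives the bis(alkenyl)borate 18; low-valent (monovalent) nickel, formed in situ from the borate, abstracts iodine from C-8, the primary radical closes 6-endo onto the CH2 terminus (C-9) of the isopropylvinyl group, and one-electron oxidation of the resulting α-boryl radical anion by nickel triggers the 1,2-shift of the ring alkenyl carbon C-6 from boron to C-10, so that a six-membered boracycle contracts to the cyclopentane with boron left exocyclic. The closest known reactions are the Zweifel olefination of bis(alkenyl)borates and the nickel-catalysed or radical–polar crossover conjunctive couplings of vinylboron ate complexes with alkyl iodides; only the tethering of the iodide to the migrating group is new. The ring is closed by 6-endo-trig radical cyclisation followed by ring contraction through the 1,2-metallate shift, in which the C-5=C-6 double bond migrates intact. The new stereocentre C-10 should be controlled by the angular C-7 methyl, the isopropyl group taking the open α face and the boryl group the β face. The step needs 6-endo rather than 5-exo attack and reaction at the isopropylvinyl rather than the ring alkenyl unit: the fully substituted boron-bearing C-10 blocks 5-exo attack, the α-boryl radical anion from 6-endo attack is stabilised, and attack on the ring alkene would require a four-membered ring.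

Step 12
Reactants: 19 tertiary allylic boronic ester
Product: 21 diol (C-5 α-OH; C-6 α-H and so trans ring fusion; C-10 β-OH; C-1 α-OSiEt3), via C-5 alkylborane 20 (not isolated)
Conditions: BH3·THF, THF, 0 °C → rt; NaOH, H2O2, 0 °C → rt
Reagents that add atoms: hydrogen peroxide OO
Why: Hydroboration–oxidation, in which borane should add syn and anti-Markovnikov to the trisubstituted C-5=C-6 bond from the α face, away from the angular methyl and the C-10 boryl group (boron to C-5, hydrogen to C-6), and alkaline peroxide then oxidises both C–B bonds with retention, C-10–B giving the β tertiary alcohol.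

Step 13
Reactants: 21 diol
Product: 22 C-5 3-methylbutanoate of 21
Conditions: 3-methylbutanoyl chloride, pyridine, DMAP (cat.), CH2Cl2, 0 °C
Reagents that add atoms: 3-methylbutanoyl chloride CC(C)CC(=O)Cl
Why: Acylation with an acid chloride and DMAP takes place at the secondary C-5 hydroxyl only, the tertiary C-10 hydroxyl being too hindered.

Step 14
Reactants: 22 C-5 3-methylbutanoate
Product: 23 C-1 alcohol (desilylated 22)
Conditions: HF·pyridine, pyridine, THF, 0 °C
Reagents that add atoms: none
Why: Buffered fluoride desilylation frees the C-1 hydroxyl without base, which avoids Payne rearrangement of the epoxy alcohol and acyl migration.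

Step 15
Reactants: 23 C-1 alcohol
Product: 24 target CNP0137153.1
Conditions: Ac2O, pyridine, DMAP (cat.), CH2Cl2, rt
Reagents that add atoms: acetic anhydride CC(=O)OC(C)=O
Why: Acetylation of the only remaining secondary alcohol gives the target, the tertiary alcohol not reacting under these conditions.

**Compound list**

1 | methyl 2-methyl-3-oxobutanoate | COC(=O)C(C)C(C)=O | starting material
2 | 3-bromo-2-methylprop-1-ene | C=C(C)CBr | starting material
3 | sodium lithium dianion (1,3-dienolate) of 1 | [Na+].[Li+].C=C([O-])C(C)=C([O-])OC | intermediate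
4 | methyl 2,6-dimethyl-3-oxohept-6-enoate (racemic at C-2) | COC(=O)C(C)C(=O)CCC(C)=C | intermediate
5 | (E)-but-2-enal | C/C=C/C=O | starting material
6 | (E)-but-2-ene-1,1-diyl diacetate | C/C=C/C(OC(C)=O)OC(C)=O | intermediate
7 | methyl (2R)-2-[(1R,2E)-1-acetoxybut-2-en-1-yl]-2,6-dimethyl-3-oxohept-6-enoate | CC(=O)O[C@H](/C=C/C)[C@@](C)(C(=O)OC)C(=O)CCC(C)=C | intermediate
8 | methyl (1R,7R)-7-acetoxy-1,5-dimethyl-2-oxocyclohept-5-ene-1-carboxylate | CC(=O)O[C@@H]1C=C(C)CCC(=O)[C@]1(C)C(=O)OC | intermediate
9 | potassium enolate of 8 | [K+].CC(=O)O[C@@H]1C=C(C)CC=C([O-])[C@]1(C)C(=O)OC | intermediate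
10 | methyl (1R,7R)-7-acetoxy-1,5-dimethyl-2-(trifluoromethanesulfonyloxy)cyclohepta-2,5-diene-1-carboxylate | CC(=O)O[C@@H]1C=C(C)CC=C(OS(=O)(=O)C(F)(F)F)[C@]1(C)C(=O)OC | intermediate
11 | (6R,7R)-6-hydroxy-7-(hydroxymethyl)-4,7-dimethylcyclohepta-1,4-dien-1-yl trifluoromethanesulfonate | O[C@@H]1C=C(C)CC=C(OS(=O)(=O)C(F)(F)F)[C@]1(C)CO | intermediate
12 | enol triflate epoxy diol (α-oxirane at C-2/C-3, C-1 α-OH, C-7 β-CH3 α-CH2OH, triflate on C-6) | O[C@@H]1[C@@H]2O[C@]2(C)CC=C(OS(=O)(=O)C(F)(F)F)[C@]1(C)CO | intermediate
13 | alkenylboronic ester diol (pinacolboryl on C-6) | O[C@@H]1[C@@H]2O[C@]2(C)CC=C(B3OC(C)(C)C(C)(C)O3)[C@]1(C)CO | intermediate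
14 | neopentyl iodide (C-8 CH2I, C-1 α-OH) | O[C@@H]1[C@@H]2O[C@]2(C)CC=C(B3OC(C)(C)C(C)(C)O3)[C@]1(C)CI | intermediate
15 | triethylsilyl ether of 14 (C-1 α-OSiEt3) | CC[Si](CC)(CC)O[C@@H]1[C@@H]2O[C@]2(C)CC=C(B3OC(C)(C)C(C)(C)O3)[C@]1(C)CI | intermediate
16 | 2-bromo-3-methylbut-1-ene | C=C(Br)C(C)C | starting material
17 | (3-methylbut-1-en-2-yl)lithium | [Li]C(=C)C(C)C | intermediate
18 | lithium bis(alkenyl)(pinacolato)borate from 15 and 17 | [Li+].CC[Si](CC)(CC)O[C@@H]1[C@@H]2O[C@]2(C)CC=C([B-]3(C(=C)C(C)C)OC(C)(C)C(C)(C)O3)[C@]1(C)CI | intermediate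
19 | tertiary allylic boronic ester, cyclopentane closed (C-5=C-6, C-10 β-Bpin α-i-Pr, C-7 β-CH3, C-1 α-OSiEt3, α-oxirane) | CC[Si](CC)(CC)O[C@@H]1[C@@H]2O[C@]2(C)CC=C2[C@]1(C)CC[C@@]2(B3OC(C)(C)C(C)(C)O3)C(C)C | intermediate
20 | C-5 alkylborane (C-5 α-BH2, C-6 α-H) | CC[Si](CC)(CC)O[C@@H]1[C@@H]2O[C@]2(C)C[C@H](B)[C@@H]2[C@]1(C)CC[C@@]2(B3OC(C)(C)C(C)(C)O3)C(C)C | intermediate
21 | diol (C-5 α-OH, C-6 α-H, C-10 β-OH, C-1 α-OSiEt3) | CC[Si](CC)(CC)O[C@@H]1[C@@H]2O[C@]2(C)C[C@H](O)[C@@H]2[C@]1(C)CC[C@@]2(O)C(C)C | intermediate
22 | C-5 3-methylbutanoate of 21 | CC[Si](CC)(CC)O[C@@H]1[C@@H]2O[C@]2(C)C[C@H](OC(=O)CC(C)C)[C@@H]2[C@]1(C)CC[C@@]2(O)C(C)C | intermediate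
23 | C-1 alcohol | O[C@@H]1[C@@H]2O[C@]2(C)C[C@H](OC(=O)CC(C)C)[C@@H]2[C@]1(C)CC[C@@]2(O)C(C)C | intermediate
24 | CNP0137153.1 (C-1 α-acetate, α-oxirane, C-5 α-3-methylbutanoate, C-10 β-OH) | CC(=O)O[C@@H]1[C@@H]2O[C@]2(C)C[C@H](OC(=O)CC(C)C)[C@@H]2[C@]1(C)CC[C@@]2(O)C(C)C | target

Total step count: 15. Longest linear sequence: 14 steps (steps 1 and 3 to 15; step 2 is a one-step side branch).

**Steps most likely to fail**

1. Step 11 (Proposed new method). The borate could be diverted before the metallate shift by 5-exo closure of the C-8 radical onto C-10, by a ring-expanding 1,2-vinyl shift of that radical through C-6, or by direct cross-coupling at nickel. Fallback, with known chemistry and the two bonds made one after the other: setting out from 12, both hydroxyls are silylated (Et3SiCl, imidazole) to give the bis(triethylsilyl) ether F1. Swern oxidation cleaves and oxidises the primary silyl ether selectively to the neopentyl aldehyde F2. Horner–Wadsworth–Emmons olefination with dimethyl (3-methyl-2-oxobutyl)phosphonate and Ba(OH)2 gives the E-enone F3, and conjugate reduction with [CuH(PPh3)]6 gives the saturated isopropyl ketone F4. Intramolecular Nozaki–Hiyama–Kishi addition of the vinyl triflate to the ketone (CrCl2, cat. NiCl2, DMF) closes the cyclopentane as the tertiary allylic alcohol F5, with the isopropyl group expected on the α face away from the angular methyl. Hydroboration–oxidation as in step 12 then returns to the route at 21.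

2. Step 12. Borane may attack from the β face, which would give the cis-fused C-5/C-6 epimer, or may reduce the oxirane. Fallback: setting out from 19, hydroboration–oxidation is run without regard to facial selectivity and the crude diol is oxidised at C-5 with Dess–Martin periodinane. Brief treatment with DBU equilibrates C-6 of the β-hydroxy ketone to the trans-fused C-5 ketone F6, in which C-5 lies cis to the C-10 hydroxyl and the C-7 methyl and trans to the isopropyl group. Hydroxyl-directed anti reduction with Me4NBH(OAc)3 (Evans–Saksena), with hydride delivered from the C-10 β-hydroxyl, returns to the route at 21.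

3. Step 3. Facial discrimination of the acyclic enolate may be poor (low diastereoselectivity at the quaternary carbon), or attack may leak to the methyl-bearing allyl terminus. Fallback: setting out from 4 and 5, the titanium enolate of 4 (TiCl4, Et3N, CH2Cl2, −78 °C) adds 1,2 to (E)-but-2-enal to give, after chromatographic separation of diastereomers, the racemic aldol F7. Kinetic resolution with Candida antarctica lipase B and vinyl acetate acetylates the (1R)-alcohol and returns to the route at 7.

**Further compounds**

F1 | step 11 | C-1,C-8 bis(triethylsilyl) ether of 12 | CC[Si](CC)(CC)O[C@@H]1[C@@H]2O[C@]2(C)CC=C(OS(=O)(=O)C(F)(F)F)[C@]1(C)CO[Si](CC)(CC)CC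
F2 | step 11 | C-8 aldehyde (C-1 α-OSiEt3, enol triflate, α-oxirane) | CC[Si](CC)(CC)O[C@@H]1[C@@H]2O[C@]2(C)CC=C(OS(=O)(=O)C(F)(F)F)[C@]1(C)C=O
F3 | step 11 | (E)-enone from olefination of F2 (C-8=C-9, C-10 ketone with isopropyl) | CC[Si](CC)(CC)O[C@@H]1[C@@H]2O[C@]2(C)CC=C(OS(=O)(=O)C(F)(F)F)[C@]1(C)/C=C/C(=O)C(C)C
F4 | step 11 | saturated isopropyl ketone (C-10 ketone, enol triflate at C-6) | CC[Si](CC)(CC)O[C@@H]1[C@@H]2O[C@]2(C)CC=C(OS(=O)(=O)C(F)(F)F)[C@]1(C)CCC(=O)C(C)C
F5 | step 11 | tertiary allylic alcohol (C-10 β-OH α-i-Pr, C-5=C-6, C-1 α-OSiEt3) | CC[Si](CC)(CC)O[C@@H]1[C@@H]2O[C@]2(C)CC=C2[C@]1(C)CC[C@@]2(O)C(C)C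
F6 | step 12 | trans-fused C-5 ketone (C-6 α-H, C-10 β-OH, C-1 α-OSiEt3) | CC[Si](CC)(CC)O[C@@H]1[C@@H]2O[C@]2(C)CC(=O)[C@@H]2[C@]1(C)CC[C@@]2(O)C(C)C
F7 | step 3 | racemic methyl (2R*)-2-[(1R*,2E)-1-hydroxybut-2-en-1-yl]-2,6-dimethyl-3-oxohept-6-enoate (one enantiomer drawn) | O[C@H](/C=C/C)[C@@](C)(C(=O)OC)C(=O)CCC(C)=C
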